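**Plan**

Labels (lignan numbering): ArA = 4-hydroxy-3-methoxyphenyl on C7, carried as its pivalate ArP = 3-methoxy-4-(pivaloyloxy)phenyl; ArB = 3-methoxy-4-[(3-methylbut-2-en-1-yl)oxy]phenyl on C7'; C8 and C8' are the ring-fusion carbons, C9 and C9' the OCH2 carbons; ring 1 = O1–C7–C8–C8'–C9', ring 2 = O2–C7'–C8'–C8–C9.
Retrosynthesis: after the phenol ester and the C9 oxidation level are adjusted, ring 2 is cut at C8–C9 and O2–C9 (CO/H2 across a C7=C8 enol ether, lactol closure); then C7–ArA (Suzuki coupling of a lactone-derived ketene acetal phosphate), O1–C7 (lactone) and C8'–C7' (aldol) are cut, and last the prenyl O–C bond.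
Enabling feature: C9 is a lone carbon on C8, bonded to O2 and flanked by the C7–H carbon, so with ring 1 held as a 5-aryl-2,3-dihydrofuran the C7' hydroxyl is homoallylic to C7=C8 and can steer a syn addition of H (to C7) and CHO (to C8) that ends as the ring 2 lactol.
Forward order: prenyl vanillin and a succinate imide are joined by an aldol reaction (C8'–C7'), ring 1 is made as a γ-lactone and turned into the aryl dihydrofuran, ring 2 follows by directed hydroformylation, then C9 is deoxygenated and the phenol freed.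
Stereochemistry: C8' and C7' come from the (S)-4-benzyloxazolidinone syn-aldol; C8 and C7 come from the hydroxyl-directed syn addition on the face of ring 1 that carries the C8' side chain.

Key step: step 10

Assumption: the SMILES is read as the 7S,8R,7'S,8'R isomer (both aryl groups exo on the cis-fused furofuran), and lactol 19 is used as its C9 epimer mixture because step 11 removes that centre.

**Route**

Step 1
Reactants: 1 vanillin; 2 prenyl bromide (1-bromo-3-methylbut-2-ene)
Product: 3 3-methoxy-4-[(3-methylbut-2-en-1-yl)oxy]benzaldehyde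
Conditions: K2CO3, DMF, rt
Reagents that add atoms: none
Why: Williamson ether synthesis of a phenoxide with a primary allylic bromide is routine, and carbonate in DMF should give O-alkylation only.

Step 2
Reactants: 4 (S)-4-benzyl-1,3-oxazolidin-2-one; 5 methyl 4-chloro-4-oxobutanoate
Product: 7 (S)-4-benzyl-3-(4-methoxy-4-oxobutanoyl)-1,3-oxazolidin-2-one, via lithium oxazolidinide 6 (not isolated)
Conditions: n-BuLi, THF, −78 °C; then 5, −78 → 0 °C
Reagents that add atoms: none
Why: N-acylation of the lithiated Evans auxiliary with an acid chloride is the standard entry to acyl oxazolidinones, and the acid chloride should react far faster than the methyl ester.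

Step 3
Reactants: 7 (S)-4-benzyl-3-(4-methoxy-4-oxobutanoyl)-1,3-oxazolidin-2-one; 3 3-methoxy-4-[(3-methylbut-2-en-1-yl)oxy]benzaldehyde
Product: 9 methyl (3S)-4-[(4S)-4-benzyl-2-oxo-1,3-oxazolidin-3-yl]-3-[(S)-hydroxy(ArB)methyl]-4-oxobutanoate, via dibutylboron Z-enolate 8 (not isolated)
Conditions: Bu2BOTf, i-Pr2NEt, CH2Cl2, −78 → 0 °C; then 3, −78 → 0 °C; pH 7 buffer, MeOH, H2O2, 0 °C
Reagents that add atoms: none
Why: Evans boron syn-aldol reaction, in which the imide (not the ester) is enolised to the Z-enolate and this reacts through a chair Zimmerman–Traxler transition state on the face away from the benzyl group of the (S)-auxiliary, setting C8' and C7' syn in the absolute sense the target needs.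

Step 4
Reactants: 9 methyl (3S)-4-[(4S)-4-benzyl-2-oxo-1,3-oxazolidin-3-yl]-3-[(S)-hydroxy(ArB)methyl]-4-oxobutanoate
Product: 10 methyl (3S)-4-[(4S)-4-benzyl-2-oxo-1,3-oxazolidin-3-yl]-3-[(S)-(tert-butyldimethylsilyloxy)(ArB)methyl]-4-oxobutanoate
Conditions: TBSOTf, 2,6-lutidine, CH2Cl2, −78 → 0 °C (crude 9 used at once)
Reagents that add atoms: tert-butyldimethylsilyl trifluoromethanesulfonate, CC(C)(C)[Si](C)(C)OS(=O)(=O)C(F)(F)F
Why: Silyl ether formation with a silyl triflate and lutidine is standard for hindered aldol hydroxyls and, run directly on crude 9, should block the C7' oxygen before it can lactonise onto the methyl ester or undergo retro-aldol cleavage.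

Step 5
Reactants: 10 methyl (3S)-4-[(4S)-4-benzyl-2-oxo-1,3-oxazolidin-3-yl]-3-[(S)-(tert-butyldimethylsilyloxy)(ArB)methyl]-4-oxobutanoate
Product: 12 (4R)-4-[(S)-(tert-butyldimethylsilyloxy)(ArB)methyl]dihydrofuran-2(3H)-one, via hydroxy ester 11 (not isolated)
Conditions: NaBH4, THF/H2O (3:1), 0 °C → rt; then PPTS (cat.), CH2Cl2, rt
Reagents that add atoms: none
Why: Reductive cleavage of the N-acyl oxazolidinone by borohydride in wet THF should give the primary C9' alcohol without touching the methyl ester, and the γ-hydroxy ester then lactonises (5-exo-trig acyl substitution) to ring 1 at the lactone level with both stereocentres untouched.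

Step 6
Reactants: 13 2-methoxy-4-(4,4,5,5-tetramethyl-1,3,2-dioxaborolan-2-yl)phenol
Product: 14 2-methoxy-4-(4,4,5,5-tetramethyl-1,3,2-dioxaborolan-2-yl)phenyl pivalate
Conditions: PivCl, Et3N, DMAP (cat.), CH2Cl2, 0 °C → rt
Reagents that add atoms: pivaloyl chloride, CC(C)(C)C(Cl)=O
Why: Acylation of a phenol gives the pivalate, chosen because it should survive buffered fluoride in step 9, offers no exchange site to the phosphinite in step 10 and lowers the donor power of ArA during the Lewis acid step 11.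

Step 7
Reactants: 12 (4R)-4-[(S)-(tert-butyldimethylsilyloxy)(ArB)methyl]dihydrofuran-2(3H)-one
Product: 15 (4R)-4-[(S)-(tert-butyldimethylsilyloxy)(ArB)methyl]-4,5-dihydrofuran-2-yl diphenyl phosphate
Conditions: KN(SiMe3)2 added to 12 and (PhO)2P(O)Cl, THF/DMPU, −78 °C; used without storage
Reagents that add atoms: diphenyl chlorophosphate, O=P(Cl)(Oc1ccccc1)Oc1ccccc1
Why: O-phosphorylation of a lactone potassium enolate under in situ trapping is the established way to ketene acetal phosphates, which are sturdier than the corresponding triflates and behave as vinyl electrophiles.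

Step 8
Reactants: 15 (4R)-4-[(S)-(tert-butyldimethylsilyloxy)(ArB)methyl]-4,5-dihydrofuran-2-yl diphenyl phosphate; 14 2-methoxy-4-(4,4,5,5-tetramethyl-1,3,2-dioxaborolan-2-yl)phenyl pivalate
Product: 16 4-[(4R)-4-[(S)-(tert-butyldimethylsilyloxy)(ArB)methyl]-4,5-dihydrofuran-2-yl]-2-methoxyphenyl pivalate
Conditions: Pd(PPh3)4 (5 mol %), K3PO4, dioxane/H2O (10:1), 60 °C
Reagents that add atoms: none
Why: Suzuki–Miyaura coupling of a ketene acetal phosphate with an arylboronate under zerovalent palladium forms the C7–ArA bond and leaves C7=C8 as the enol ether of ring 1, while the aryl pivalate and the prenyl ether should be inert to palladium here.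

Step 9
Reactants: 16 4-[(4R)-4-[(S)-(tert-butyldimethylsilyloxy)(ArB)methyl]-4,5-dihydrofuran-2-yl]-2-methoxyphenyl pivalate
Product: 17 4-[(4R)-4-[(S)-hydroxy(ArB)methyl]-4,5-dihydrofuran-2-yl]-2-methoxyphenyl pivalate
Conditions: Bu4NF, AcOH (1:1), THF, 0 °C → rt
Reagents that add atoms: none
Why: Fluoride desilylation removes the alkyl silyl ether, and the acetic acid buffer should keep the medium from cleaving the aryl pivalate while staying too weakly acidic to hydrate the enol ether.

Step 10
Reactants: 17 4-[(4R)-4-[(S)-hydroxy(ArB)methyl]-4,5-dihydrofuran-2-yl]-2-methoxyphenyl pivalate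
Product: 19 4-[(1S,3aR,4S,6aS)-4-ArB-6-hydroxytetrahydro-1H,3H-furo[3,4-c]furan-1-yl]-2-methoxyphenyl pivalate (C9 epimers), via hydroxy aldehyde 18 (not isolated)
Conditions: Rh(acac)(CO)2 (2 mol %), Ph2POMe (20 mol %), CO/H2 (1:1, 40 bar), 4 Å MS, THF, 50 °C
Reagents that add atoms: carbon monoxide, [C-]#[O+]
Why: Proposed new method: methyl diphenylphosphinite should exchange its methoxy group for the C7' hydroxyl of 17 (the sieves take up the methanol), the tethered monovalent rhodium hydride then adds syn across C7=C8 with hydrogen going to C7 and rhodium to C8, CO inserts and hydrogenolysis releases aldehyde 18 while the phosphinite passes to the next molecule of 17; the closest known reaction type is the branched-selective hydroformylation of homoallylic alcohols under a catalytic, reversibly bound phosphinite directing group, which gives γ-lactols but has not been shown on a cyclic trisubstituted aryl enol ether. Ring 2 closes by 5-exo-trig addition of the C7' hydroxyl to the C9 formyl group, which is possible only because the formyl group is delivered cis to the C8' side chain. C8 is set by delivery of rhodium from the tether to the face of ring 1 that carries the side chain, C7 by the syn addition of hydrogen on that same face (so ArP ends trans to C9, exo), and C9 of the lactol is left uncontrolled because step 11 removes it. Regioselectivity is needed and should come from the six-membered P–O–C7'–C8'–C8–Rh chelate together with the fully substituted C7, which cannot accept the formyl group; facial selectivity is needed against the steric preference for the open face and is secured by the covalent P–O tether. The chelated C8–Rh bond has no syn β-hydrogen on C8', so migration of the double bond should be slow, and the prenyl double bond, trisubstituted and undirected, should stay untouched.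

Step 11
Reactants: 19 4-[(1S,3aR,4S,6aS)-4-ArB-6-hydroxytetrahydro-1H,3H-furo[3,4-c]furan-1-yl]-2-methoxyphenyl pivalate
Product: 20 4-[(1S,3aR,4S,6aR)-4-ArB-tetrahydro-1H,3H-furo[3,4-c]furan-1-yl]-2-methoxyphenyl pivalate
Conditions: Et3SiH, BF3·OEt2, CH2Cl2, −78 °C; Et3N then aq. NaHCO3 quench at −78 °C
Reagents that add atoms: none
Why: Ionic reduction of a lactol, in which BF3 ionises the hemiacetal to the C9 oxocarbenium ion and triethylsilane reduces it at −78 °C, a temperature at which the benzylic ethers at C7 (further deactivated by the pivalate) and C7' and the prenyl ether should not ionise, so no stereocentre is touched.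

Step 12
Reactants: 20 4-[(1S,3aR,4S,6aR)-4-ArB-tetrahydro-1H,3H-furo[3,4-c]furan-1-yl]-2-methoxyphenyl pivalate
Product: 21 4-[(1S,3aR,4S,6aR)-4-ArB-tetrahydro-1H,3H-furo[3,4-c]furan-1-yl]-2-methoxyphenol (CNP0185952.1)
Conditions: K2CO3 (0.5 equiv), MeOH/THF, rt
Reagents that add atoms: none
Why: Base-mediated transesterification of the aryl pivalate with methanol frees the phenol under conditions to which the furofuran ethers and the prenyl ether are inert.

**Compound list**

1 | vanillin (4-hydroxy-3-methoxybenzaldehyde) | COc1cc(C=O)ccc1O | starting material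
2 | prenyl bromide (1-bromo-3-methylbut-2-ene) | CC(C)=CCBr | starting material
3 | 3-methoxy-4-[(3-methylbut-2-en-1-yl)oxy]benzaldehyde | COc1cc(C=O)ccc1OCC=C(C)C | intermediate
4 | (S)-4-benzyl-1,3-oxazolidin-2-one | O=C1N[C@@H](Cc2ccccc2)CO1 | starting material
5 | methyl 4-chloro-4-oxobutanoate | COC(=O)CCC(Cl)=O | starting material
6 | lithium salt of 4 (N-lithio oxazolidinone, not isolated) | [Li]N1[C@@H](Cc2ccccc2)COC1=O | intermediate
7 | (S)-4-benzyl-3-(4-methoxy-4-oxobutanoyl)-1,3-oxazolidin-2-one | COC(=O)CCC(=O)N1[C@@H](Cc2ccccc2)COC1=O | intermediate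
8 | dibutylboron Z-enolate of 7 (not isolated) | COC(=O)C/C=C(\OB(CCCC)CCCC)N1[C@@H](Cc2ccccc2)COC1=O | intermediate
9 | methyl (3S)-4-[(4S)-4-benzyl-2-oxo-1,3-oxazolidin-3-yl]-3-[(S)-hydroxy(ArB)methyl]-4-oxobutanoate | COC(=O)C[C@@H]([C@H](O)c1ccc(OCC=C(C)C)c(OC)c1)C(=O)N1[C@@H](Cc2ccccc2)COC1=O | intermediate
10 | tert-butyldimethylsilyl ether of 9 | COC(=O)C[C@@H]([C@H](O[Si](C)(C)C(C)(C)C)c1ccc(OCC=C(C)C)c(OC)c1)C(=O)N1[C@@H](Cc2ccccc2)COC1=O | intermediate
11 | methyl (3R)-3-[(S)-(tert-butyldimethylsilyloxy)(ArB)methyl]-4-hydroxybutanoate (not isolated) | COC(=O)C[C@@H]([C@H](O[Si](C)(C)C(C)(C)C)c1ccc(OCC=C(C)C)c(OC)c1)CO | intermediate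
12 | (4R)-4-[(S)-(tert-butyldimethylsilyloxy)(ArB)methyl]dihydrofuran-2(3H)-one | O=C1C[C@@H]([C@H](O[Si](C)(C)C(C)(C)C)c2ccc(OCC=C(C)C)c(OC)c2)CO1 | intermediate
13 | 2-methoxy-4-(4,4,5,5-tetramethyl-1,3,2-dioxaborolan-2-yl)phenol | COc1cc(B2OC(C)(C)C(C)(C)O2)ccc1O | starting material
14 | 2-methoxy-4-(4,4,5,5-tetramethyl-1,3,2-dioxaborolan-2-yl)phenyl pivalate | COc1cc(B2OC(C)(C)C(C)(C)O2)ccc1OC(=O)C(C)(C)C | intermediate
15 | (4R)-4-[(S)-(tert-butyldimethylsilyloxy)(ArB)methyl]-4,5-dihydrofuran-2-yl diphenyl phosphate | O=P(Oc1ccccc1)(Oc1ccccc1)OC1=C[C@@H]([C@H](O[Si](C)(C)C(C)(C)C)c2ccc(OCC=C(C)C)c(OC)c2)CO1 | intermediate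
16 | 4-[(4R)-4-[(S)-(tert-butyldimethylsilyloxy)(ArB)methyl]-4,5-dihydrofuran-2-yl]-2-methoxyphenyl pivalate | COc1cc(C2=C[C@@H]([C@H](O[Si](C)(C)C(C)(C)C)c3ccc(OCC=C(C)C)c(OC)c3)CO2)ccc1OC(=O)C(C)(C)C | intermediate
17 | 4-[(4R)-4-[(S)-hydroxy(ArB)methyl]-4,5-dihydrofuran-2-yl]-2-methoxyphenyl pivalate (key-step precursor) | COc1cc(C2=C[C@@H]([C@H](O)c3ccc(OCC=C(C)C)c(OC)c3)CO2)ccc1OC(=O)C(C)(C)C | intermediate
18 | 4-[(2S,3S,4R)-3-formyl-4-[(S)-hydroxy(ArB)methyl]tetrahydrofuran-2-yl]-2-methoxyphenyl pivalate (not isolated) | COc1cc([C@H]2OC[C@H]([C@H](O)c3ccc(OCC=C(C)C)c(OC)c3)[C@@H]2C=O)ccc1OC(=O)C(C)(C)C | intermediate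
19 | 4-[(1S,3aR,4S,6aS)-4-ArB-6-hydroxytetrahydro-1H,3H-furo[3,4-c]furan-1-yl]-2-methoxyphenyl pivalate (C9 lactol, epimers at C9) | COc1cc([C@H]2OC[C@H]3[C@@H]2C(O)O[C@@H]3c2ccc(OCC=C(C)C)c(OC)c2)ccc1OC(=O)C(C)(C)C | intermediate
20 | 4-[(1S,3aR,4S,6aR)-4-ArB-tetrahydro-1H,3H-furo[3,4-c]furan-1-yl]-2-methoxyphenyl pivalate | COc1cc([C@H]2OC[C@H]3[C@@H]2CO[C@@H]3c2ccc(OCC=C(C)C)c(OC)c2)ccc1OC(=O)C(C)(C)C | intermediate
21 | 4-[(1S,3aR,4S,6aR)-4-ArB-tetrahydro-1H,3H-furo[3,4-c]furan-1-yl]-2-methoxyphenol (7S,8R,7'S,8'R) | COc1cc([C@H]2OC[C@H]3[C@@H]2CO[C@@H]3c2ccc(OCC=C(C)C)c(OC)c2)ccc1O | target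

**Step count**

Total: 12 steps. Longest linear sequence: 10 steps (steps 1, 3, 4, 5, 7, 8, 9, 10, 11, 12).

**Steps most likely to fail**

Step 10. The catalyst may not turn over on a trisubstituted aryl enol ether, the formyl group may be delivered with poor facial or regiochemical control, or C7=C8 may be hydrogenated instead. The fallback uses known chemistry and closes both rings by benzylic etherification; it sets out from lactone 12 and comes back at 21. Vanillin 1 is silylated (TBSCl, imidazole, DMF) to 4-(tert-butyldimethylsilyloxy)-3-methoxybenzaldehyde F1. The lithium enolate of 12 (LiN(i-Pr)2, THF, −78 °C) adds to it anti to the C8' substituent and should give the trans-3,4-disubstituted aldol lactone F2 (the C7 carbinol is a mixture, which does not matter). LiAlH4 in THF opens the lactone to the silyl-protected triol F3, and Bu4NF removes both silyl ethers to give the tetraol phenol F4. Catalytic camphorsulfonic acid in CH2Cl2 at 0 °C then closes O1–C7 and O2–C7' through the benzylic cations, a closure known to favour the exo,exo furofuran, and should give 21 directly.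

Step 7. The five-membered lactone enolate may ring-open or be phosphorylated on carbon, and the ketene acetal phosphate may hydrolyse before it is coupled. The fallback replaces cross-coupling by carbonyl addition and dehydration; it sets out from lactone 12 and comes back at 17. Commercial 4-bromo-2-methoxyphenol is silylated (i-Pr3SiCl, imidazole) to (4-bromo-2-methoxyphenoxy)triisopropylsilane F5. Bromine–lithium exchange (n-BuLi, THF, −78 °C) and addition to 12 should stop at the γ-hydroxy aryl ketone F6, which is in equilibrium with its cyclic hemiketal. MsCl and Et3N dehydrate the hemiketal to the bis-silylated 5-aryl-2,3-dihydrofuran F7, and Bu4NF removes both silyl groups to give the phenol carbinol F8. PivCl with K2CO3 in acetone acylates the phenoxide in preference to the hindered C7' alcohol and gives 17.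

Step 11. The Lewis acid may ionise the benzylic C7'–O2 bond or the prenyl ether, leading to epimerisation, reductive ring opening or loss of the prenyl group. The fallback is acid-free; it sets out from lactol 19 and comes back at 20. NaBH4 (THF/EtOH, 0 °C) reduces the open hydroxy aldehyde form to the 1,4-diol F9. PPh3 and DIAD (THF, 0 °C) then activate the primary C9 hydroxyl, which the C7' hydroxyl displaces with retention at C7', closing ring 2 as the ether 20.

**Further compounds**

F1 | step 10 | 4-(tert-butyldimethylsilyloxy)-3-methoxybenzaldehyde | COc1cc(C=O)ccc1O[Si](C)(C)C(C)(C)C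
F2 | step 10 | (3S,4R)-3-[hydroxy(4-(tert-butyldimethylsilyloxy)-3-methoxyphenyl)methyl]-4-[(S)-(tert-butyldimethylsilyloxy)(ArB)methyl]dihydrofuran-2(3H)-one (carbinol epimers) | COc1cc(C(O)[C@H]2C(=O)OC[C@@H]2[C@H](O[Si](C)(C)C(C)(C)C)c2ccc(OCC=C(C)C)c(OC)c2)ccc1O[Si](C)(C)C(C)(C)C
F3 | step 10 | (2R,3R)-2-[hydroxy(4-(tert-butyldimethylsilyloxy)-3-methoxyphenyl)methyl]-3-[(S)-(tert-butyldimethylsilyloxy)(ArB)methyl]butane-1,4-diol | COc1cc(C(O)[C@@H](CO)[C@H](CO)[C@H](O[Si](C)(C)C(C)(C)C)c2ccc(OCC=C(C)C)c(OC)c2)ccc1O[Si](C)(C)C(C)(C)C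
F4 | step 10 | (2R,3R)-2-[hydroxy(4-hydroxy-3-methoxyphenyl)methyl]-3-[(S)-hydroxy(ArB)methyl]butane-1,4-diol | COc1cc(C(O)[C@@H](CO)[C@H](CO)[C@H](O)c2ccc(OCC=C(C)C)c(OC)c2)ccc1O
F5 | step 7 | (4-bromo-2-methoxyphenoxy)triisopropylsilane | COc1cc(Br)ccc1O[Si](C(C)C)(C(C)C)C(C)C
F6 | step 7 | (3R,4S)-4-(tert-butyldimethylsilyloxy)-3-(hydroxymethyl)-4-ArB-1-[3-methoxy-4-(triisopropylsilyloxy)phenyl]butan-1-one | COc1cc(C(=O)C[C@@H]([C@H](O[Si](C)(C)C(C)(C)C)c2ccc(OCC=C(C)C)c(OC)c2)CO)ccc1O[Si](C(C)C)(C(C)C)C(C)C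
F7 | step 7 | (4R)-4-[(S)-(tert-butyldimethylsilyloxy)(ArB)methyl]-2-[3-methoxy-4-(triisopropylsilyloxy)phenyl]-4,5-dihydrofuran | COc1cc(C2=C[C@@H]([C@H](O[Si](C)(C)C(C)(C)C)c3ccc(OCC=C(C)C)c(OC)c3)CO2)ccc1O[Si](C(C)C)(C(C)C)C(C)C
F8 | step 7 | 4-[(4R)-4-[(S)-hydroxy(ArB)methyl]-4,5-dihydrofuran-2-yl]-2-methoxyphenol | COc1cc(C2=C[C@@H]([C@H](O)c3ccc(OCC=C(C)C)c(OC)c3)CO2)ccc1O
F9 | step 11 | 4-[(2S,3R,4R)-3-(hydroxymethyl)-4-[(S)-hydroxy(ArB)methyl]tetrahydrofuran-2-yl]-2-methoxyphenyl pivalate | COc1cc([C@H]2OC[C@H]([C@H](O)c3ccc(OCC=C(C)C)c(OC)c3)[C@@H]2CO)ccc1OC(=O)C(C)(C)C
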